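Remark on the chemistry: ring A is numbered C1 (bonded to the benzofuran), C2 (bearing the chain), C3 and C5 (oxygenated); the chain runs from benzylic C1' to the terminal methylene C8'; TIPS is triisopropylsilyl; in the oxazaborolidine reduction the isopropenyl group is assumed to act as the larger carbonyl substituent. All structures were re-derived from the target SMILES (C6' is R, C2'=C3' is E) and no correction was needed.

## Structural features

The target is a 2-arylbenzofuran: a benzofuran with a hydroxyl at C6 is bonded through its C2 to C1 of ring A, a benzene ring hydroxylated at C3 and C5. Ring A carries at C2, between the C3 hydroxyl and the benzofuran, a ten-carbon chain: benzylic C1', an E trisubstituted C2'=C3' alkene with its methyl on C3', two methylenes, a secondary allylic carbinol at C6' and a 1,1-disubstituted C7'=C8' alkene with a methyl on C7'. C6' (R) is the only stereocentre and has no stereogenic neighbour, so it must be set by absolute induction. The fragile groups are the three free phenols (electron-rich, easily oxidised), the ortho-allyl phenol motif, which closes to a chroman under acid, the ionisable allylic alcohol, and the doubly activated C1' methylene. The real difficulty is to make the C1'–C2' bond at the most crowded position of ring A while fixing the C2'=C3' geometry and carrying the remote chiral carbinol; direct C-allylation of the resorcinol would not be regioselective. The key step exploits the fact that the C3' methyl is cis to C1': this is the arrangement left when methyl and a metal add syn across a terminal C2'≡C3' alkyne and the metal is then replaced by the ring A benzylic carbon.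

## Logic of the disconnections

22 ⇒ 21. The three phenolic O–H bonds are replaced by O–Si bonds. The phenols would quench the alane and make the benzylic electrophile collapse to a quinone methide, so they must be masked by groups that come off without acid. The forward step has to be a buffered fluoride cleavage that leaves the ortho-allyl phenol and the allylic alcohol untouched.

21 ⇒ 19 + 12 (through 20). The C1'–C2' bond and the C3'–CH3 bond are cut. This divides the molecule into a small chiral alkyne, a benzylic chloride and a methyl donor, and turns the alkene geometry into a consequence of syn carbometalation. The forward step demands regioselective methylalumination, stereoretentive alkenyl transfer to palladium, tolerance of the carbinol as its aluminium alkoxide, and a benzylic chloride that survives Lewis acidic aluminium; for this reason 12 is a chloride rather than a bromide, is fully silylated with bulky groups, and the excess AlMe3 is removed before 12 is added.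

19 ⇒ 18. The C6'–H bond is cut, so the stereocentre becomes a prochiral ketone. The gain is that the only stereocentre is set on an eight-carbon fragment by a catalytic reduction. The demand is facial discrimination between an isopropenyl and a 3-butynyl substituent without hydroboration of the alkyne.

18 ⇒ 15 + 16 (through 17). The C6'–C7' bond is cut between the acyl carbon and the alkenyl carbon. Both pieces are simple; the forward acylation must stop at the ketone and must cope with the acidic alkyne hydrogen.

15 ⇒ 13 (through 14). The amide C–N bond is cut; the acid only has to be activated mildly.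

12 ⇒ 10 (through 11) ⇒ 9. The C1'–Cl bond is traced to a C1'–O bond and then to the formyl group. The electrophile is thereby generated in the last operation before the coupling, under non-acidic conditions, and is never stored.

9 ⇒ 4 + 8. The bond between C1 of ring A and C2 of the benzofuran is cut. This gives an ortho-bromobenzaldehyde and a heteroaryl boronate; the forward coupling must be quick enough to beat protodeboronation and mild enough for the silyl ethers next to the formyl group.

8 ⇒ 6 (through 7) ⇒ 5. The C2–B bond and the O–Si bond are cut; the forward metalation relies on the acidity of the benzofuran C2–H.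

4 ⇒ 3 ⇒ 1 (through 2). The two O–Si bonds and the bond from ring A C2 to the formyl carbon are cut. The symmetric 1 has two equivalent positions para to one hydroxyl and ortho to the other, so the substitution pattern of ring A is fixed by a single electrophilic formylation, which only has to avoid the position between the two hydroxyls.

## Other disconnections considered

Alternative 1: The cut lies inside ring A: bonds C3–C4, C5–C6 and C2–C3 are broken, which leads to cyclobutenone A2 (the benzofuran on its C3, the complete silyl-protected chain on C4) and the silyloxyalkyne A3. In the forward sense, heating A2 with A3 would open the four-membered ring to a vinylketene, which adds the electron-rich alkyne in a [2+2] sense. A second four-electron ring opening, a six-electron electrocyclisation and tautomerisation would then give phenol A1 (Danheiser benzannulation), and fluoride would take A1 to 22.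
- In its favour: the substitution pattern of ring A is dictated by the connectivity of the cascade, the process is thermal and metal-free, and no benzylic halide is needed.
- Against it here: A2 is an enolisable 4-monosubstituted cyclobutenone that must already carry the E alkene, the stereocentre and an allylic silyl ether. Its assembly is long and of uncertain regiochemistry, A3 is a sensitive reagent, and the geometry of C2'=C3' still has to be set somewhere earlier.
- Comparison: on regiochemical certainty of ring A the alternative is the equal of the chosen plan, and on avoiding a labile benzylic chloride it is the better. On mechanism, the pericyclic cascade is attractive but puts the whole chain through prolonged heating. On step economy the chosen plan is clearly shorter, because it forms the chain–arene bond and the alkene geometry in one operation from two fragments of three and seven steps.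

Alternative 2: The cut is at the far end of the chain: the C6' carbinol and the C7'=C8' methylene are traced to epoxy alcohol A4 and further to the C8'-hydroxylated allylic alcohol A5. In the forward sense, Ti(OiPr)4, D-(−)-diethyl tartrate and tert-butyl hydroperoxide would epoxidise the C6'=C7' alkene of A5 under direction of the C8' hydroxyl (Sharpless asymmetric epoxidation) to give A4 with both new centres R. Conversion of the C8' hydroxyl into iodide A6 and reductive opening with zinc would move the oxygen to C6', unveil the terminal methylene, and arrive at 21.
- In its favour: an (E)-2-methyl-2-en-1-ol is among the best substrates for this epoxidation, the sense of induction is predictable, and the directing hydroxyl guarantees that the C2'=C3' alkene is left alone.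
- Against it here: A5 needs either a selective allylic oxidation of one methyl group of a geranyl side chain next to an electron-rich arene or a pre-oxidised chain fragment. Three further operations then follow on the most advanced intermediate, through an acid-sensitive trisubstituted epoxide, and the C1'–C2' bond and the E alkene are not addressed at all.
- Comparison: on enantiocontrol the alternative is the equal or the better of the chosen ketone reduction, whose two carbonyl substituents differ less in size. On chemoselectivity the two are equal. On step economy it is worse, since the chosen plan sets the stereocentre in three steps on an eight-carbon fragment.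

Alternative 3: The cut is the C2=C3 double bond of the furan, which leads to phosphonium salt A8, the ester formed from ring A acid A9 and the phenolic phosphonium salt A10. In the forward sense, Et3N would deprotonate A8 to the ylide, which attacks the neighbouring ester carbonyl; loss of the phosphine oxide closes the furan (intramolecular Wittig reaction) and gives A7, which fluoride would convert into 22.
- In its favour: the aryl–heteroaryl bond is made without palladium and without a heteroaryl boronate prone to protodeboronation, the base is mild, and the position of the aryl group on the furan cannot be in doubt.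
- Against it here: A9 must already bear the chain ortho to the carboxyl, so the C1'–C2' bond and the alkene geometry still have to be created, now on a ring whose ester is not compatible with excess AlMe3. The 2,6-disubstituted benzoate is hindered toward both acylation of A10 and ylide attack, acyl migration to 3-aroylbenzofurans is a recognised side path of this closure, and the carbinol needs its own protecting group.
- Comparison: on regiochemistry the alternative is the equal of the Suzuki coupling, and on robustness of the heteroaryl partner it is the better. On mechanism, it moves the difficult steric demand from a cross-coupling to a carbonyl addition at a doubly ortho-substituted ester. On step economy it is worse, because protection of the carbinol and the construction of A9 add steps.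

Key step: step 11

## Route

Step 1
Reactants: 1 5-bromoresorcinol (5-bromobenzene-1,3-diol)
Product: 3 2-bromo-4,6-dihydroxybenzaldehyde, via aryl iminium chloride 2 (not isolated)
Conditions: POCl3, DMF, MeCN, −15 °C → rt; then H2O, 50 °C
Reagents that add atoms: N,N-dimethylformamide, CN(C)C=O; water, O
Why: Vilsmeier–Haack formylation; the chloroiminium ion should attack para to one hydroxyl and ortho to the other (two positions equivalent by symmetry) rather than between the hydroxyls, as with other 5-substituted resorcinols, and hydrolysis of 2 releases the aldehyde.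

Step 2
Reactants: 3 2-bromo-4,6-dihydroxybenzaldehyde
Product: 4 2-bromo-4,6-bis(triisopropylsilyloxy)benzaldehyde
Conditions: TIPSOTf, 2,6-lutidine, CH2Cl2, 0 °C → rt
Reagents that add atoms: triisopropylsilyl trifluoromethanesulfonate, CC(C)[Si](OS(=O)(=O)C(F)(F)F)(C(C)C)C(C)C
Why: O-silylation; the silyl triflate is reactive enough for the hydrogen-bonded ortho hydroxyl, and the bulky ethers should withstand the later base, hydride and organoaluminium conditions.

Step 3
Reactants: 5 benzofuran-6-ol
Product: 6 6-(triisopropylsilyloxy)benzofuran
Conditions: TIPSCl, imidazole, DMF, rt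
Reagents that add atoms: triisopropylsilyl chloride, CC(C)[Si](Cl)(C(C)C)C(C)C
Why: Standard silylation of a phenol; the bulky ether is inert to butyllithium at low temperature.

Step 4
Reactants: 6 6-(triisopropylsilyloxy)benzofuran
Product: 8 2-[6-(triisopropylsilyloxy)benzofuran-2-yl]-4,4,5,5-tetramethyl-1,3,2-dioxaborolane, via 2-lithiobenzofuran 7 (not isolated)
Conditions: n-BuLi, THF, −78 °C; then iPrOBpin, −78 °C → rt; H2O
Reagents that add atoms: 2-isopropoxy-4,4,5,5-tetramethyl-1,3,2-dioxaborolane, CC(C)OB1OC(C)(C)C(C)(C)O1
Why: Directed deprotonation–borylation; C2–H is the most acidic position of a benzofuran, the 2-lithio species is stable at −78 °C, and the pinacol ester is chosen because it is less prone to protodeboronation than the free boronic acid.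

Step 5
Reactants: 4 2-bromo-4,6-bis(triisopropylsilyloxy)benzaldehyde; 8 2-[6-(triisopropylsilyloxy)benzofuran-2-yl]-4,4,5,5-tetramethyl-1,3,2-dioxaborolane
Product: 9 2-[6-(triisopropylsilyloxy)benzofuran-2-yl]-4,6-bis(triisopropylsilyloxy)benzaldehyde
Conditions: Pd(OAc)2 (3 mol %), SPhos (6 mol %), K3PO4, toluene/H2O (10:1), 60 °C
Reagents that add atoms: none
Why: Suzuki–Miyaura coupling; the bromide is activated by the ortho formyl group, and a fast dialkylbiarylphosphine catalyst with a mild phosphate base at moderate temperature should outrun protodeboronation and spare the aryl silyl ethers.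

Step 6
Reactants: 9 2-[6-(triisopropylsilyloxy)benzofuran-2-yl]-4,6-bis(triisopropylsilyloxy)benzaldehyde
Product: 10 [2-(6-(triisopropylsilyloxy)benzofuran-2-yl)-4,6-bis(triisopropylsilyloxy)phenyl]methanol
Conditions: NaBH4, THF/MeOH, 0 °C
Reagents that add atoms: none
Why: Borohydride reduction of an aryl aldehyde; at 0 °C the bulky ortho silyl ether should not migrate to the new benzylic oxygen.

Step 7
Reactants: 10 [2-(6-(triisopropylsilyloxy)benzofuran-2-yl)-4,6-bis(triisopropylsilyloxy)phenyl]methanol
Product: 12 2-[2-(chloromethyl)-3,5-bis(triisopropylsilyloxy)phenyl]-6-(triisopropylsilyloxy)benzofuran, via benzylic mesylate 11 (not isolated)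
Conditions: MsCl, Et3N, LiCl, THF, 0 °C → rt; rapid filtration through base-washed silica; used at once
Reagents that add atoms: lithium chloride, [Li+].[Cl-]; methanesulfonyl chloride, CS(=O)(=O)Cl (its chloride joins the chloride pool)
Why: Sulfonylation followed by chloride displacement at an electron-rich benzylic carbon; the medium stays basic so no silyl ether is lost, and the chloride is preferred to the bromide because it ionises less readily.

Step 8
Reactants: 13 pent-4-ynoic acid
Product: 15 N-methoxy-N-methylpent-4-ynamide, via acyl imidazole 14 (not isolated)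
Conditions: CDI, CH2Cl2, rt; then MeNHOMe·HCl, rt
Reagents that add atoms: N,O-dimethylhydroxylamine hydrochloride, CNOC.Cl
Why: Weinreb amide formation through the acyl imidazole; the conditions are neutral and the terminal alkyne is a spectator.

Step 9
Reactants: 15 N-methoxy-N-methylpent-4-ynamide; 16 2-bromopropene
Product: 18 2-methylhept-1-en-6-yn-3-one, via isopropenylmagnesium bromide 17 (not isolated)
Conditions: 16, Mg, THF, 40 °C; then 15 (2.3 equiv of 17), THF, −20 → 0 °C; inverse quench into cold 1 M HCl
Reagents that add atoms: none
Why: Weinreb ketone synthesis; one equivalent of 17 deprotonates the alkyne and the second adds to the amide to give a chelated tetrahedral magnesium species that cannot add again, and the acidic inverse quench keeps the liberated hydroxylamine protonated so that it should not add to the enone.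

Step 10
Reactants: 18 2-methylhept-1-en-6-yn-3-one
Product: 19 (R)-2-methylhept-1-en-6-yn-3-ol
Conditions: (S)-2-methyl-CBS-oxazaborolidine (0.2 equiv), catecholborane, toluene, −78 °C; then MeOH, aq NaOH wash
Reagents that add atoms: none
Why: Corey–Bakshi–Shibata reduction; the ketone should bind the catalyst with the branched sp2 isopropenyl group in the position of the large substituent, so hydride is delivered with the same topicity that turns acetophenone into (R)-1-phenylethanol, giving R at the carbinol, and catecholborane at −78 °C should not hydroborate the alkyne or the alkene.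

Step 11
Reactants: 19 (R)-2-methylhept-1-en-6-yn-3-ol; 12 2-[2-(chloromethyl)-3,5-bis(triisopropylsilyloxy)phenyl]-6-(triisopropylsilyloxy)benzofuran
Product: 21 (3R,6E)-8-[2-(6-(triisopropylsilyloxy)benzofuran-2-yl)-4,6-bis(triisopropylsilyloxy)phenyl]-2,6-dimethylocta-1,6-dien-3-ol, via alkenylalane alkoxide 20 (not isolated)
Conditions: 19 (1.4 equiv), AlMe3 (3.5 equiv per 19), Cp2ZrCl2 (0.25 equiv), CH2Cl2, 0 °C → rt; volatiles removed in vacuo; THF, 12, Pd(PPh3)4 (5 mol %), rt; aq potassium sodium tartrate
Reagents that add atoms: trimethylaluminium, C[Al](C)C
Why: AlMe3 first converts the carbinol into its dimethylaluminium alkoxide with loss of methane, so the stereocentre travels as a non-ionisable spectator. Cp2ZrCl2 and AlMe3 then form a methylzirconocene species polarised by aluminium that adds methyl and metal across the terminal alkyne through a four-centre syn transition state, methyl to internal C3' and the metal, after exchange to aluminium, to terminal C2', which gives 20. The closest known reaction type is the zirconium-catalysed methylalumination of terminal alkynes followed by palladium-catalysed coupling of the alkenylalane with a benzylic halide (a Negishi-type alkenyl–benzyl coupling). After the volatile excess of AlMe3 has been pumped off, zerovalent palladium inserts into the C1'–Cl bond of 12, the alkenyl group passes from aluminium to palladium with retention, and reductive elimination forms C1'–C2'. No ring is closed and no stereocentre is created; the only stereochemical element set is the E geometry, which follows from syn addition and stereoretentive coupling and leaves the new methyl cis to C1'. The step needs regioselective metalation (secured by the terminal alkyne, which puts the metal on the unhindered carbon), chemoselectivity over the C7'=C8' alkene (a 1,1-disubstituted alkene is not carbometalated under these conditions) and alkenyl rather than methyl transfer to palladium (sp2 groups transmetalate faster, and removal of free AlMe3 reinforces this). The three bulky silyl ethers keep acidic protons away from the alane and prevent quinone methide formation from 12.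

Step 12
Reactants: 21 (3R,6E)-8-[2-(6-(triisopropylsilyloxy)benzofuran-2-yl)-4,6-bis(triisopropylsilyloxy)phenyl]-2,6-dimethylocta-1,6-dien-3-ol
Product: 22 5-(6-hydroxybenzofuran-2-yl)-4-[(2E,6R)-6-hydroxy-3,7-dimethylocta-2,7-dien-1-yl]benzene-1,3-diol
Conditions: Bu4NF, AcOH (1:1, 3.5 equiv), THF, 0 °C → rt
Reagents that add atoms: none
Why: Fluoride cleavage of aryl silyl ethers; buffering with acetic acid keeps the medium near neutral, so neither phenoxide oxidation nor acid-induced chroman formation or allylic ionisation should occur, and the stereocentre is not touched.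

## Compound list

1 | 5-bromoresorcinol | Oc1cc(O)cc(Br)c1 | starting material
2 | [(2-bromo-4,6-dihydroxyphenyl)methylidene]dimethyliminium chloride | C[N+](C)=Cc1c(O)cc(O)cc1Br.[Cl-] | intermediate (not isolated)
3 | 2-bromo-4,6-dihydroxybenzaldehyde | O=Cc1c(O)cc(O)cc1Br | intermediate
4 | 2-bromo-4,6-bis(triisopropylsilyloxy)benzaldehyde | O=Cc1c(O[Si](C(C)C)(C(C)C)C(C)C)cc(O[Si](C(C)C)(C(C)C)C(C)C)cc1Br | intermediate
5 | benzofuran-6-ol | Oc1ccc2ccoc2c1 | starting material
6 | 6-(triisopropylsilyloxy)benzofuran | CC(C)[Si](Oc1ccc2ccoc2c1)(C(C)C)C(C)C | intermediate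
7 | [6-(triisopropylsilyloxy)benzofuran-2-yl]lithium | [Li]c1cc2ccc(O[Si](C(C)C)(C(C)C)C(C)C)cc2o1 | intermediate (not isolated)
8 | 2-[6-(triisopropylsilyloxy)benzofuran-2-yl]-4,4,5,5-tetramethyl-1,3,2-dioxaborolane | CC1(C)OB(OC1(C)C)c1cc2ccc(O[Si](C(C)C)(C(C)C)C(C)C)cc2o1 | intermediate
9 | 2-[6-(triisopropylsilyloxy)benzofuran-2-yl]-4,6-bis(triisopropylsilyloxy)benzaldehyde | O=Cc1c(O[Si](C(C)C)(C(C)C)C(C)C)cc(O[Si](C(C)C)(C(C)C)C(C)C)cc1-c1cc2ccc(O[Si](C(C)C)(C(C)C)C(C)C)cc2o1 | intermediate
10 | [2-(6-(triisopropylsilyloxy)benzofuran-2-yl)-4,6-bis(triisopropylsilyloxy)phenyl]methanol | OCc1c(O[Si](C(C)C)(C(C)C)C(C)C)cc(O[Si](C(C)C)(C(C)C)C(C)C)cc1-c1cc2ccc(O[Si](C(C)C)(C(C)C)C(C)C)cc2o1 | intermediate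
11 | [2-(6-(triisopropylsilyloxy)benzofuran-2-yl)-4,6-bis(triisopropylsilyloxy)phenyl]methyl methanesulfonate | CS(=O)(=O)OCc1c(O[Si](C(C)C)(C(C)C)C(C)C)cc(O[Si](C(C)C)(C(C)C)C(C)C)cc1-c1cc2ccc(O[Si](C(C)C)(C(C)C)C(C)C)cc2o1 | intermediate (not isolated)
12 | 2-[2-(chloromethyl)-3,5-bis(triisopropylsilyloxy)phenyl]-6-(triisopropylsilyloxy)benzofuran | ClCc1c(O[Si](C(C)C)(C(C)C)C(C)C)cc(O[Si](C(C)C)(C(C)C)C(C)C)cc1-c1cc2ccc(O[Si](C(C)C)(C(C)C)C(C)C)cc2o1 | intermediate (used crude)
13 | pent-4-ynoic acid | C#CCCC(=O)O | starting material
14 | 1-(imidazol-1-yl)pent-4-yn-1-one | C#CCCC(=O)n1ccnc1 | intermediate (not isolated)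
15 | N-methoxy-N-methylpent-4-ynamide | C#CCCC(=O)N(C)OC | intermediate
16 | 2-bromopropene | C=C(C)Br | starting material
17 | isopropenylmagnesium bromide | C=C(C)[Mg]Br | intermediate (not isolated)
18 | 2-methylhept-1-en-6-yn-3-one | C=C(C)C(=O)CCC#C | intermediate
19 | (R)-2-methylhept-1-en-6-yn-3-ol | C=C(C)[C@H](O)CCC#C | intermediate
20 | dimethylaluminium alkoxide of (R,E)-7-(dimethylalumanyl)-2,6-dimethylhepta-1,6-dien-3-ol | C=C(C)[C@H](O[Al](C)C)CC/C(C)=C/[Al](C)C | intermediate (not isolated)
21 | (3R,6E)-8-[2-(6-(triisopropylsilyloxy)benzofuran-2-yl)-4,6-bis(triisopropylsilyloxy)phenyl]-2,6-dimethylocta-1,6-dien-3-ol | C=C(C)[C@H](O)CC/C(C)=C/Cc1c(O[Si](C(C)C)(C(C)C)C(C)C)cc(O[Si](C(C)C)(C(C)C)C(C)C)cc1-c1cc2ccc(O[Si](C(C)C)(C(C)C)C(C)C)cc2o1 | intermediate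
22 | 5-(6-hydroxybenzofuran-2-yl)-4-[(2E,6R)-6-hydroxy-3,7-dimethylocta-2,7-dien-1-yl]benzene-1,3-diol | C=C(C)[C@H](O)CC/C(C)=C/Cc1c(O)cc(O)cc1-c1cc2ccc(O)cc2o1 | target

## Step count and least certain steps

Total step count: 12. Longest linear sequence: 7 steps (steps 1, 2, 5, 6, 7, 11, 12 from 1; the benzofuran branch, steps 3, 4, 5, 6, 7, 11, 12, is equally long; the alkyne branch joins after three steps).

Step 11 (key step). The processes most likely to interfere are:
- incomplete carbometalation of the alkyne that carries an aluminium alkoxide;
- transfer of methyl instead of alkenyl to palladium;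
- Lewis acid ionisation of the electron-rich benzylic chloride, leading to self-alkylation of the arene or benzofuran, or to methylation;
- slow oxidative addition at a benzylic carbon flanked by two ortho substituents.

Fallback with the polarity of the coupling reversed, setting out from 19 and 12 and coming back to the route at 22. Compound 19 is methylaluminated as in step 11 (through 20) and the alane is quenched with I2 to give (R,E)-7-iodo-2,6-dimethylhepta-1,6-dien-3-ol F1. Et3SiCl and imidazole convert this into its triethylsilyl ether F2. Compound 12 is stirred with zinc dust and LiCl in THF to give the benzylzinc chloride F3, which is coupled with F2 under Pd(PPh3)4 (Negishi coupling of a benzylzinc reagent with an alkenyl iodide, retention of geometry) to give the triethylsilyl ether of 21, F4. Buffered Bu4NF then removes all four silyl groups and delivers 22.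

Step 10. Facial discrimination may be poor, because the isopropenyl and 3-butynyl groups do not differ greatly in size, and some hydroboration of the alkyne could occur if the temperature rises. Fallback by resolution, setting out from 18 and coming back at 19. Luche reduction (NaBH4, CeCl3·7H2O, MeOH) gives racemic 2-methylhept-1-en-6-yn-3-ol F5. Sharpless kinetic resolution (Ti(OiPr)4, L-(+)-diisopropyl tartrate, tert-butyl hydroperoxide about 0.6 equiv, 4 Å molecular sieves, CH2Cl2, −20 °C) should epoxidise the S enantiomer to the erythro epoxy alcohol (S)-1-[(R)-2-methyloxiran-2-yl]pent-4-yn-1-ol F6 and leave the R alcohol 19, at the cost of at most half of the material.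

Step 5. Protodeboronation of the 2-benzofuranyl boronate in aqueous base and hydroxide-induced loss of the silyl ethers ortho and para to the formyl group may compete with a coupling that is slowed by the ortho substituent. Fallback without boron or aqueous base, setting out from 6 and 4 and coming back at 9. Compound 6 is lithiated as in step 4 (through 7) and transmetalated with ZnCl2 to [6-(triisopropylsilyloxy)benzofuran-2-yl]zinc chloride F7, which is coupled with 4 under Pd(OAc)2/SPhos in THF at rt to 50 °C (Negishi coupling; arylzinc halides do not add to the aldehyde) to give 9.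

Step 1. Electrophilic attack may go partly to the position between the two hydroxyls, a second formylation may follow, or O-formylation may consume reagent. Fallback by halogen–metal exchange, setting out from 1 and coming back at 4. Compound 1 is silylated (TIPSCl, imidazole) to 1-bromo-3,5-bis(triisopropylsilyloxy)benzene F8. Iodination with N-iodosuccinimide in MeCN is expected to occur next to bromine, the position between the two bulky silyl ethers being blocked, to give 1-bromo-2-iodo-3,5-bis(triisopropylsilyloxy)benzene F9. Selective iodine–magnesium exchange with iPrMgCl·LiCl in THF at −40 °C gives [2-bromo-4,6-bis(triisopropylsilyloxy)phenyl]magnesium chloride F10, which is formylated with DMF to give 4.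

## Further compounds

F1 | step 11 | (R,E)-7-iodo-2,6-dimethylhepta-1,6-dien-3-ol | C=C(C)[C@H](O)CC/C(C)=C/I
F2 | step 11 | (R,E)-triethyl[(7-iodo-2,6-dimethylhepta-1,6-dien-3-yl)oxy]silane | C=C(C)[C@H](O[Si](CC)(CC)CC)CC/C(C)=C/I
F3 | step 11 | {[2-(6-(triisopropylsilyloxy)benzofuran-2-yl)-4,6-bis(triisopropylsilyloxy)phenyl]methyl}zinc chloride | Cl[Zn]Cc1c(O[Si](C(C)C)(C(C)C)C(C)C)cc(O[Si](C(C)C)(C(C)C)C(C)C)cc1-c1cc2ccc(O[Si](C(C)C)(C(C)C)C(C)C)cc2o1
F4 | step 11 | triethylsilyl ether of 21 at the C6' carbinol | C=C(C)[C@H](O[Si](CC)(CC)CC)CC/C(C)=C/Cc1c(O[Si](C(C)C)(C(C)C)C(C)C)cc(O[Si](C(C)C)(C(C)C)C(C)C)cc1-c1cc2ccc(O[Si](C(C)C)(C(C)C)C(C)C)cc2o1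
F5 | step 10 | racemic 2-methylhept-1-en-6-yn-3-ol | C=C(C)C(O)CCC#C
F6 | step 10 | (S)-1-[(R)-2-methyloxiran-2-yl]pent-4-yn-1-ol | C[C@@]1(CO1)[C@@H](O)CCC#C
F7 | step 5 | [6-(triisopropylsilyloxy)benzofuran-2-yl]zinc chloride | Cl[Zn]c1cc2ccc(O[Si](C(C)C)(C(C)C)C(C)C)cc2o1
F8 | step 1 | 1-bromo-3,5-bis(triisopropylsilyloxy)benzene | Brc1cc(O[Si](C(C)C)(C(C)C)C(C)C)cc(O[Si](C(C)C)(C(C)C)C(C)C)c1
F9 | step 1 | 1-bromo-2-iodo-3,5-bis(triisopropylsilyloxy)benzene | Brc1cc(O[Si](C(C)C)(C(C)C)C(C)C)cc(O[Si](C(C)C)(C(C)C)C(C)C)c1I
F10 | step 1 | [2-bromo-4,6-bis(triisopropylsilyloxy)phenyl]magnesium chloride | Cl[Mg]c1c(Br)cc(O[Si](C(C)C)(C(C)C)C(C)C)cc1O[Si](C(C)C)(C(C)C)C(C)C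
A1 | alternative 1 | 22 with the C5 and benzofuran hydroxyls as triisopropylsilyl ethers, the carbinol as tert-butyldimethylsilyl ether and the C3 hydroxyl free | C=C(C)[C@H](O[Si](C)(C)C(C)(C)C)CC/C(C)=C/Cc1c(O)cc(O[Si](C(C)C)(C(C)C)C(C)C)cc1-c1cc2ccc(O[Si](C(C)C)(C(C)C)C(C)C)cc2o1
A2 | alternative 1 | 4-[(2E,6R)-6-(tert-butyldimethylsilyloxy)-3,7-dimethylocta-2,7-dien-1-yl]-3-[6-(triisopropylsilyloxy)benzofuran-2-yl]cyclobut-2-en-1-one (either configuration at the ring carbon C4) | C=C(C)[C@H](O[Si](C)(C)C(C)(C)C)CC/C(C)=C/CC1C(=O)C=C1c1cc2ccc(O[Si](C(C)C)(C(C)C)C(C)C)cc2o1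
A3 | alternative 1 | (triisopropylsilyloxy)ethyne | C#CO[Si](C(C)C)(C(C)C)C(C)C
A4 | alternative 2 | (6'R,7'R)-6',7'-epoxy-8'-ol of the tris(triisopropylsilyl)-protected geranyl arene | OC[C@@]1(C)O[C@@H]1CC/C(C)=C/Cc1c(O[Si](C(C)C)(C(C)C)C(C)C)cc(O[Si](C(C)C)(C(C)C)C(C)C)cc1-c1cc2ccc(O[Si](C(C)C)(C(C)C)C(C)C)cc2o1
A5 | alternative 2 | (2'E,6'E)-8'-hydroxygeranyl arene, tris(triisopropylsilyl) ether | OC/C(C)=C/CC/C(C)=C/Cc1c(O[Si](C(C)C)(C(C)C)C(C)C)cc(O[Si](C(C)C)(C(C)C)C(C)C)cc1-c1cc2ccc(O[Si](C(C)C)(C(C)C)C(C)C)cc2o1
A6 | alternative 2 | 8'-iodo-6',7'-epoxide derived from A4 (same spatial arrangement; 6'R,7'S by the change of priorities) | IC[C@@]1(C)O[C@@H]1CC/C(C)=C/Cc1c(O[Si](C(C)C)(C(C)C)C(C)C)cc(O[Si](C(C)C)(C(C)C)C(C)C)cc1-c1cc2ccc(O[Si](C(C)C)(C(C)C)C(C)C)cc2o1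
A7 | alternative 3 | 22 as its tris(triisopropylsilyl) phenol ether and tert-butyldimethylsilyl carbinol ether | C=C(C)[C@H](O[Si](C)(C)C(C)(C)C)CC/C(C)=C/Cc1c(O[Si](C(C)C)(C(C)C)C(C)C)cc(O[Si](C(C)C)(C(C)C)C(C)C)cc1-c1cc2ccc(O[Si](C(C)C)(C(C)C)C(C)C)cc2o1
A8 | alternative 3 | {2-[2-((2E,6R)-6-(tert-butyldimethylsilyloxy)-3,7-dimethylocta-2,7-dien-1-yl)-3,5-bis(triisopropylsilyloxy)benzoyloxy]-4-(triisopropylsilyloxy)benzyl}triphenylphosphonium bromide | C=C(C)[C@H](O[Si](C)(C)C(C)(C)C)CC/C(C)=C/Cc1c(O[Si](C(C)C)(C(C)C)C(C)C)cc(O[Si](C(C)C)(C(C)C)C(C)C)cc1C(=O)Oc1cc(O[Si](C(C)C)(C(C)C)C(C)C)ccc1C[P+](c1ccccc1)(c1ccccc1)c1ccccc1.[Br-]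
A9 | alternative 3 | 2-[(2E,6R)-6-(tert-butyldimethylsilyloxy)-3,7-dimethylocta-2,7-dien-1-yl]-3,5-bis(triisopropylsilyloxy)benzoic acid | C=C(C)[C@H](O[Si](C)(C)C(C)(C)C)CC/C(C)=C/Cc1c(O[Si](C(C)C)(C(C)C)C(C)C)cc(O[Si](C(C)C)(C(C)C)C(C)C)cc1C(=O)O
A10 | alternative 3 | [2-hydroxy-4-(triisopropylsilyloxy)benzyl]triphenylphosphonium bromide | Oc1cc(O[Si](C(C)C)(C(C)C)C(C)C)ccc1C[P+](c1ccccc1)(c1ccccc1)c1ccccc1.[Br-]
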